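With 32 µM of second catalyst against 14 mM of starting material, the second catalyst is a small charge, and the readings show something fading, so I ask how much target each flask can still make.

the same everywhere: starting material 14 mM; free catalyst 0.70 mM; second catalyst 32 µM
- Monday's: partner 24 mM; run made earlier
- Friday's: partner 47 mM; run made earlier
- teal: partner 35.0 mM; time 12 h
- red: partner 52.0 mM; time 12 h

| run | time / h | target / % | starting material / % | intermediate / % |
|---|---|---|---|---|
| Monday's | 2.00 | 13.5 | 29.9 | 56.5 |
| Monday's | 4.00 | 23.4 | 25.2 | 50.4 |
| Monday's | 6.00 | 30.0 | 23.3 | 45.9 |
| Monday's | 8.00 | 34.9 | 20.9 | 44.5 |
| Friday's | 2.00 | 24.5 | 27.0 | 47.8 |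
| Friday's | 4.00 | 41.6 | 19.7 | 38.5 |
| Friday's | 6.00 | 51.6 | 16.2 | 31.7 |
| Friday's | 8.00 | 59.7 | 14.2 | 27.2 |

(scatter of a reading: 0.5 percentage points)

- a reading or a percentage of target counts all its forms, free or not

- which of these there is most of at the end, counted by the starting material in it, teal (starting material / intermediate / target)
- which of these there is most of at the end, counted by the starting material in it, red (starting material / intermediate / target)
- the largest of these amounts at the end, in percent of the starting material charged, teal
- the largest of these amounts at the end, in percent of the starting material charged, red

At the last readings, intermediate holds about 66.9% of the unconverted pool. I call k the rate of target divided by intermediate and by free c(partner), with partner used one for one. From the first pair of readings to the last, k falls from 0.0721 L mol⁻¹ min⁻¹ to 0.0464 L mol⁻¹ min⁻¹ on Monday's run, and from 0.0779 L mol⁻¹ min⁻¹ to 0.0585 L mol⁻¹ min⁻¹ on Friday's.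

Dividing that fall by the target made meanwhile takes time out. Carried on in a straight line, k reaches zero at a target level I call the reach: 57.8% on Monday's run, 123% on Friday's. Friday's reach is twice Monday's, and so is its partner. So I carry the reach per unit of free c(partner), 29.3 L mol⁻¹.

The rate of target is then 0.146 h⁻¹ times the unconverted share times the distance to the reach. I integrate from 2.00 h, where the line through both runs gives 18.8% for teal and 26.9% for red. With partner at its charge, the reaches are 102% and 152%, which give target 63.7% in teal and 80.4% in red.

The weak link is that partner, which gets used. With its mean over the run, the reaches are 85.6% and 130%, and target comes to 56.7% in teal, more than its intermediate at 29.0%, and 74.7% in red. I commit to target in both.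

The forecast also names target in both, at 57% for teal and 71% for red, and it differs from me in holding that “the apparent rate constant falls with time, not with target level”.

The flasks give target at 55.5% in teal and target at 72.5% in red.

    partner + second catalyst + intermediate → second catalyst + target (k = 4590 L² mol⁻² min⁻¹)
    crystals ⇌ target, rate k2*(cs2 - [target]) while solid is left; crystals form when [target] > cs2 (solubility = 0.510 mM, k = 0.0440 min⁻¹)
    starting material + free catalyst ⇌ free catalyst + intermediate (K = 2.09, k = 33.0 L mol⁻¹ min⁻¹)
    starting material + second catalyst → spent catalyst (k = 0.650 L mol⁻¹ min⁻¹)

Neither flask is at rest at 12 h. Left until 120 h, teal reaches 73.5% of target, with 0.0839% of its second catalyst remaining, and the reach, taken with the partner then free, is 72.3%. Red reaches 98.1%, with 7.25% of its second catalyst remaining, and its reach on the same footing is 112%, above the whole charge.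

Red's reach of 130%, run on to 30 h, gives 92.1% of target. The computed flask holds 88.1%.

The data come from a simulation with made-up constants, and the scatter is random.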